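**Retrosynthetic overview**

1. The target is an (R)-2-hydroxy-1,3-diarylpropan-1-one (chain: C1 = C=O on ring A, C2 = carbinol, C3 = benzylic CH2 on ring B); the last event is removal of four aryl MOM ethers.
2. C3–H ⇐ C3–Br ⇐ C3–O: the ketol is treated as a trans-α,β-epoxy ketone opened reductively at C3, so the C2–OH oxygen is the oxirane oxygen and C3 travels one oxidation level too high.
3. C2–C3 ⇐ catalytic asymmetric Darzens condensation of the ring-A chloromethyl ketone (C2 donor) with the ring-B benzaldehyde (C3 acceptor); the oxirane C2–O–C3 is the only ring formed and it is temporary, both benzene rings are bought.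
4. Enabling feature: C2 carries an oxygen next to the aryl C1=O (an opened glycidic ketone), and C3 is benzylic on ring B, para to the ring-B C4–O and meta to the ring-B C3–O, so the C3–O bond ionises selectively while C2–O and its configuration stay.
5. Ring A: resorcinol, MOM protection, two directed ortho-lithiations (prenyl, then chloroacetyl). Ring B: 3-bromo-4,5-dihydroxybenzaldehyde, MOM protection, Stille prenylation.

Key step: step 6

Of the pseudoenantiomeric cinchonidine- and cinchonine-derived ammonium salts, whichever delivers the (2R,3S)-epoxide is the one used.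

**Route**

Step 1
Reactants: 1 resorcinol
Product: 2 1,3-bis(methoxymethoxy)benzene
Conditions: NaH (2.4 equiv), MOMCl (2.4 equiv), DMF, 0 °C to rt
Reagents that add atoms: chloromethyl methyl ether, COCCl
Why: Williamson-type O-alkylation of the two sodium phenoxides should give the bis-MOM ether, whose acetal oxygens later direct both lithiations and survive base, organometallics, Pd(0) and radicals.

Step 2
Reactants: 2 1,3-bis(methoxymethoxy)benzene
Product: 4 1,3-bis(methoxymethoxy)-2-(3-methylbut-2-en-1-yl)benzene, via aryllithium 3 (not isolated)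
Conditions: n-BuLi (1.1 equiv), THF, 0 °C to rt; then CuI (10 mol %), prenyl bromide (1.2 equiv), −78 °C to rt
Reagents that add atoms: prenyl bromide (1-bromo-3-methylbut-2-ene), CC(C)=CCBr
Why: Directed ortho-metalation takes place at C2 between the two cooperating OMOM groups, and copper-catalysed SN2 allylation of the aryllithium at the primary carbon of prenyl bromide should give the linear prenyl arene.

Step 3
Reactants: 4 1,3-bis(methoxymethoxy)-2-(3-methylbut-2-en-1-yl)benzene
Product: 6 2-chloro-1-[2,4-bis(methoxymethoxy)-3-(3-methylbut-2-en-1-yl)phenyl]ethan-1-one, via aryllithium 5 (not isolated)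
Conditions: s-BuLi (1.15 equiv), TMEDA (1.2 equiv), THF, −78 °C; then 2-chloro-N-methoxy-N-methylacetamide (1.3 equiv), −78 °C; AcOH (1.5 equiv), −78 °C to rt
Reagents that add atoms: 2-chloro-N-methoxy-N-methylacetamide, CON(C)C(=O)CCl
Why: A second directed ortho-metalation can only occur at C4 next to an OMOM group, and acylation of the aryllithium with the Weinreb amide stops at the chelated tetrahedral adduct, so that the chloromethyl ketone is released on quench without over-addition or loss of chloride.

Step 4
Reactants: 7 3-bromo-4,5-dihydroxybenzaldehyde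
Product: 8 3-bromo-4,5-bis(methoxymethoxy)benzaldehyde
Conditions: NaH (2.4 equiv), MOMCl (2.5 equiv), THF–DMF, 0 °C to rt
Reagents that add atoms: chloromethyl methyl ether, COCCl
Why: Williamson-type O-alkylation of the catechol dianion, which has no enolisable position, should give the bis-MOM ether and removes the acidic protons before the cross-coupling and the basic key step.

Step 5
Reactants: 8 3-bromo-4,5-bis(methoxymethoxy)benzaldehyde
Product: 9 3,4-bis(methoxymethoxy)-5-(3-methylbut-2-en-1-yl)benzaldehyde
Conditions: tributyl(prenyl)stannane (1.3 equiv), Pd(PPh3)4 (5 mol %), DMF, 90 °C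
Reagents that add atoms: tributyl(3-methylbut-2-en-1-yl)stannane, CCCC[Sn](CCCC)(CCCC)CC=C(C)C
Why: Stille cross-coupling (oxidative addition into the aryl C–Br bond, transmetalation of the allylic stannane at its tin-bearing carbon, reductive elimination) should install the linear prenyl group while the aldehyde and the MOM acetals are inert to Pd(0) and the neutral stannane.

Step 6
Reactants: 6 2-chloro-1-[2,4-bis(methoxymethoxy)-3-(3-methylbut-2-en-1-yl)phenyl]ethan-1-one; 9 3,4-bis(methoxymethoxy)-5-(3-methylbut-2-en-1-yl)benzaldehyde (1.2 equiv)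
Product: 11 [(2R,3S)-3-[3,4-bis(methoxymethoxy)-5-(3-methylbut-2-en-1-yl)phenyl]oxiran-2-yl][2,4-bis(methoxymethoxy)-3-(3-methylbut-2-en-1-yl)phenyl]methanone, via chlorohydrin aldolate 10 (not isolated)
Conditions: N-[4-(trifluoromethyl)benzyl]cinchonidinium or -cinchoninium bromide (10 mol %, whichever gives (2R,3S)-11), LiOH·H2O (2 equiv), n-Bu2O–CH2Cl2, 0 °C
Reagents that add atoms: none
Why: Solid LiOH deprotonates 6 at the interface and the enolate enters the organic phase as a contact ion pair with the chiral ammonium cation, whose C9–OH can hydrogen-bond the aldehyde; aldol addition to 9 is reversible, and the aldolate that can place O− antiperiplanar to C–Cl closes irreversibly, so the aldolate pool should drain through retro-aldol equilibration into the trans-epoxide. The closest known reaction type is the quaternary-ammonium-catalysed asymmetric Darzens condensation of aryl chloromethyl ketones with aromatic aldehydes. The only ring formed, the oxirane C2–O–C3, closes by a 3-exo-tet SN2 displacement of chloride with inversion at C2. C2 is controlled by the catalyst (face of the ion-paired enolate in the aldol step, then stereospecific inversion), and C3 follows from the trans closure and is a placeholder that steps 7 and 8 erase. The step needs trans-diastereoselectivity, one enolate face and chemoselectivity, and the substrates secure the last: 9 cannot enolise, 6 has no α′-hydrogen (no Favorskii path), and both carry only base-stable MOM ethers and isolated prenyl alkenes. The epoxide C2–H cannot enolise, so the new C2 configuration, unlike that of a free ketol, should be safe under the basic conditions.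

Step 7
Reactants: 11 [(2R,3S)-3-[3,4-bis(methoxymethoxy)-5-(3-methylbut-2-en-1-yl)phenyl]oxiran-2-yl][2,4-bis(methoxymethoxy)-3-(3-methylbut-2-en-1-yl)phenyl]methanone
Product: 12 (2S,3R)-1-[2,4-bis(methoxymethoxy)-3-(3-methylbut-2-en-1-yl)phenyl]-3-[3,4-bis(methoxymethoxy)-5-(3-methylbut-2-en-1-yl)phenyl]-3-bromo-2-hydroxypropan-1-one
Conditions: LiBr (4 equiv), AcOH (2 equiv), THF, 0 °C; neutral aqueous work-up, used without chromatography
Reagents that add atoms: lithium bromide, [Li+].[Br-]
Why: Acid-assisted halohydrin formation should open the oxirane at C3 only, because the developing positive charge is benzylic and stabilised by the para OMOM oxygen of ring B whereas C2 is deactivated by the adjacent carbonyl, so the C2–O bond and its configuration are untouched (the descriptor changes to 2S only because CHBr now outranks C=O) and the configuration at C3, drawn for inversion, is of no consequence.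

Step 8
Reactants: 12 (2S,3R)-1-[2,4-bis(methoxymethoxy)-3-(3-methylbut-2-en-1-yl)phenyl]-3-[3,4-bis(methoxymethoxy)-5-(3-methylbut-2-en-1-yl)phenyl]-3-bromo-2-hydroxypropan-1-one
Product: 13 (2R)-1-[2,4-bis(methoxymethoxy)-3-(3-methylbut-2-en-1-yl)phenyl]-3-[3,4-bis(methoxymethoxy)-5-(3-methylbut-2-en-1-yl)phenyl]-2-hydroxypropan-1-one
Conditions: Bu3SnH (1.5 equiv), Et3B (0.2 equiv), air, toluene, 0 °C to rt
Reagents that add atoms: none
Why: Radical-chain hydrodebromination with tributyltin hydride should replace the benzylic bromine by hydrogen through a benzylic radical that neither the ketol nor the trisubstituted prenyl alkenes intercept, so that C3 becomes CH2, both C3 epimers converge and C2 is 2R again by the priority change alone.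

Step 9
Reactants: 13 (2R)-1-[2,4-bis(methoxymethoxy)-3-(3-methylbut-2-en-1-yl)phenyl]-3-[3,4-bis(methoxymethoxy)-5-(3-methylbut-2-en-1-yl)phenyl]-2-hydroxypropan-1-one
Product: 14 (2R)-1-[2,4-dihydroxy-3-(3-methylbut-2-en-1-yl)phenyl]-3-[3,4-dihydroxy-5-(3-methylbut-2-en-1-yl)phenyl]-2-hydroxypropan-1-one
Conditions: HCl (1.25 M in MeOH), 0 °C to rt; solid NaHCO3
Reagents that add atoms: none
Why: Acid-catalysed transacetalisation to dimethoxymethane should free the four phenols under cold, dilute conditions in which no bond to C2 is broken and both enolisation of the ketol and addition of the phenols to the prenyl alkenes are slow.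

**Compound list**

1 | resorcinol | Oc1cccc(O)c1 | starting material
2 | 1,3-bis(methoxymethoxy)benzene | COCOc1cccc(OCOC)c1 | intermediate
3 | 2-lithio-1,3-bis(methoxymethoxy)benzene (formed in the flask) | [Li]c1c(OCOC)cccc1OCOC | intermediate
4 | 1,3-bis(methoxymethoxy)-2-(3-methylbut-2-en-1-yl)benzene | COCOc1cccc(OCOC)c1CC=C(C)C | intermediate
5 | [2,4-bis(methoxymethoxy)-3-(3-methylbut-2-en-1-yl)phenyl]lithium (formed in the flask) | [Li]c1ccc(OCOC)c(CC=C(C)C)c1OCOC | intermediate
6 | 2-chloro-1-[2,4-bis(methoxymethoxy)-3-(3-methylbut-2-en-1-yl)phenyl]ethan-1-one | ClCC(=O)c1ccc(OCOC)c(CC=C(C)C)c1OCOC | intermediate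
7 | 3-bromo-4,5-dihydroxybenzaldehyde | O=Cc1cc(O)c(O)c(Br)c1 | starting material
8 | 3-bromo-4,5-bis(methoxymethoxy)benzaldehyde | O=Cc1cc(OCOC)c(OCOC)c(Br)c1 | intermediate
9 | 3,4-bis(methoxymethoxy)-5-(3-methylbut-2-en-1-yl)benzaldehyde | O=Cc1cc(OCOC)c(OCOC)c(CC=C(C)C)c1 | intermediate
10 | (2S,3S)-1-[2,4-bis(methoxymethoxy)-3-(3-methylbut-2-en-1-yl)phenyl]-3-[3,4-bis(methoxymethoxy)-5-(3-methylbut-2-en-1-yl)phenyl]-2-chloro-3-hydroxypropan-1-one, present as its C3 alkoxide (formed in the flask) | O=C(c1ccc(OCOC)c(CC=C(C)C)c1OCOC)[C@@H](Cl)[C@@H](O)c2cc(OCOC)c(OCOC)c(CC=C(C)C)c2 | intermediate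
11 | [(2R,3S)-3-[3,4-bis(methoxymethoxy)-5-(3-methylbut-2-en-1-yl)phenyl]oxiran-2-yl][2,4-bis(methoxymethoxy)-3-(3-methylbut-2-en-1-yl)phenyl]methanone | O=C(c1ccc(OCOC)c(CC=C(C)C)c1OCOC)[C@@H]2O[C@H]2c3cc(OCOC)c(OCOC)c(CC=C(C)C)c3 | intermediate
12 | (2S,3R)-1-[2,4-bis(methoxymethoxy)-3-(3-methylbut-2-en-1-yl)phenyl]-3-[3,4-bis(methoxymethoxy)-5-(3-methylbut-2-en-1-yl)phenyl]-3-bromo-2-hydroxypropan-1-one | O=C(c1ccc(OCOC)c(CC=C(C)C)c1OCOC)[C@H](O)[C@H](Br)c2cc(OCOC)c(OCOC)c(CC=C(C)C)c2 | intermediate
13 | (2R)-1-[2,4-bis(methoxymethoxy)-3-(3-methylbut-2-en-1-yl)phenyl]-3-[3,4-bis(methoxymethoxy)-5-(3-methylbut-2-en-1-yl)phenyl]-2-hydroxypropan-1-one | CC(C)=CCc1cc(C[C@@H](O)C(=O)c2ccc(OCOC)c(CC=C(C)C)c2OCOC)cc(OCOC)c1OCOC | intermediate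
14 | (2R)-1-[2,4-dihydroxy-3-(3-methylbut-2-en-1-yl)phenyl]-3-[3,4-dihydroxy-5-(3-methylbut-2-en-1-yl)phenyl]-2-hydroxypropan-1-one | CC(C)=CCc1cc(C[C@@H](O)C(=O)c2ccc(O)c(CC=C(C)C)c2O)cc(O)c1O | target

**Step count and risks**

Total step count: 9. Longest linear sequence: 7 steps (steps 1, 2, 3, 6, 7, 8, 9).

Steps most likely to fail:

1. Step 6. With two electron-rich partners the aldol addition may be slow, retro-aldol may outrun ring closure, hydroxide may hydrolyse the C–Cl bond, or the ion pair may give too little facial discrimination at C2. The fallback sets out from 4 and 9 and comes back at 11; it builds the same C2–C3 bond without stereochemistry first and sets C2 afterwards. Aryllithium 5, made from 4 as in step 3, is quenched with N-methoxy-N-methylacetamide to give the methyl ketone 1-[2,4-bis(methoxymethoxy)-3-(3-methylbut-2-en-1-yl)phenyl]ethan-1-one F1. Claisen–Schmidt condensation of F1 with 9 (KOH, EtOH, rt) should give the chalcone (2E)-1-[2,4-bis(methoxymethoxy)-3-(3-methylbut-2-en-1-yl)phenyl]-3-[3,4-bis(methoxymethoxy)-5-(3-methylbut-2-en-1-yl)phenyl]prop-2-en-1-one F2. Juliá–Colonna epoxidation of F2 (poly-L-leucine, urea–H2O2, DBU, THF, rt), a nucleophilic epoxidation that should leave the prenyl alkenes alone and is expected to favour the (2R,3S) series, then gives 11.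

2. Step 7. The benzylic C3–Br bond of 12 may ionise and lose the C2 proton (elimination to the enol of the 1,2-diketone, which destroys the stereocenter), the benzylic cation may suffer acyl migration, or bromide may partly attack C2. The fallback sets out from 11 and comes back at 13; it replaces the halide by a sulfur nucleophile whose benzylic C–S bond does not ionise. Thiophenol (2 equiv, toluene, 80 °C, optionally catalytic ZnCl2) should open the oxirane at benzylic C3 to give (2S)-1-[2,4-bis(methoxymethoxy)-3-(3-methylbut-2-en-1-yl)phenyl]-3-[3,4-bis(methoxymethoxy)-5-(3-methylbut-2-en-1-yl)phenyl]-2-hydroxy-3-(phenylsulfanyl)propan-1-one F3 (either C3 epimer serves). Radical desulfurisation of F3 (Bu3SnH, AIBN, toluene, 90 °C) then gives 13.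

3. Step 9. Under protic acid the freed ortho-prenyl phenols may add to their prenyl double bonds (chroman formation), and acid-catalysed enolisation of the ketol may erode the C2 configuration or shift the carbonyl. The fallback sets out from 13 and comes back at 14; it replaces Brønsted-acid solvolysis by buffered silyl transfer. TMSOTf and 2,2′-bipyridyl (CH2Cl2, 0 °C) should convert the aryl MOM ethers into aryl silyl ethers and silylate the C2–OH, giving (2R)-1-[2,4-bis(trimethylsilyloxy)-3-(3-methylbut-2-en-1-yl)phenyl]-3-[3,4-bis(trimethylsilyloxy)-5-(3-methylbut-2-en-1-yl)phenyl]-2-(trimethylsilyloxy)propan-1-one F4. Hydrolysis of F4 (water, then dilute citric acid in THF, 0 °C) then gives 14.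

Further compounds
F1 | step 6 | 1-[2,4-bis(methoxymethoxy)-3-(3-methylbut-2-en-1-yl)phenyl]ethan-1-one | CC(=O)c1ccc(OCOC)c(CC=C(C)C)c1OCOC
F2 | step 6 | (2E)-1-[2,4-bis(methoxymethoxy)-3-(3-methylbut-2-en-1-yl)phenyl]-3-[3,4-bis(methoxymethoxy)-5-(3-methylbut-2-en-1-yl)phenyl]prop-2-en-1-one | O=C(/C=C/c1cc(OCOC)c(OCOC)c(CC=C(C)C)c1)c2ccc(OCOC)c(CC=C(C)C)c2OCOC
F3 | step 7 | (2S)-1-[2,4-bis(methoxymethoxy)-3-(3-methylbut-2-en-1-yl)phenyl]-3-[3,4-bis(methoxymethoxy)-5-(3-methylbut-2-en-1-yl)phenyl]-2-hydroxy-3-(phenylsulfanyl)propan-1-one | O=C(c1ccc(OCOC)c(CC=C(C)C)c1OCOC)[C@H](O)C(Sc2ccccc2)c3cc(OCOC)c(OCOC)c(CC=C(C)C)c3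
F4 | step 9 | (2R)-1-[2,4-bis(trimethylsilyloxy)-3-(3-methylbut-2-en-1-yl)phenyl]-3-[3,4-bis(trimethylsilyloxy)-5-(3-methylbut-2-en-1-yl)phenyl]-2-(trimethylsilyloxy)propan-1-one | CC(C)=CCc1cc(C[C@@H](O[Si](C)(C)C)C(=O)c2ccc(O[Si](C)(C)C)c(CC=C(C)C)c2O[Si](C)(C)C)cc(O[Si](C)(C)C)c1O[Si](C)(C)C
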